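Target cannot reach the substrate charged, because in each of these flasks you charge less second reagent than substrate, and every target carries one unit of it, so second reagent is the limiting reagent.

common to all: substrate 0.072 M; partner 0.130 M; second reagent 0.0504 M; third reagent 0.0720 M; protic impurity 7.20 mM; time 8.0 h

|  | temperature |
|---|---|
| Thursday's | 60 °C |
| Friday's | 20 °C |
| Wednesday's | 40 °C |

    substrate + partner → intermediate A (k1 = 1.77 /M/h, Ea1 = 64.0 kJ/mol)
    second reagent + intermediate A → intermediate B (k2 = 5.03 /M/h, Ea2 = 75.0 kJ/mol)
    third reagent + intermediate B → target (k3 = 13.1 /M/h, Ea3 = 54.0 kJ/mol)
    substrate + second reagent → side product (k4 = 3.42 /M/h, Ea4 = 61.0 kJ/mol)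
    third reagent → decomposition product (k5 = 2.00 × 10⁻⁴ /h, Ea5 = 110 kJ/mol)
    partner + protic impurity → quenched reagent (k6 = 13.8 /M/h, Ea6 = 67.0 kJ/mol)
    (constants at 40 °C)

- all constants are for 40 °C and move with temperature by the activation energies

- which flask leads in amount of target, in percent of the substrate charged ("all alike" within 1.5 percentage points) (Thursday's / Friday's / Wednesday's / all alike)
- how much target is there at the end, in percent of the substrate charged: Thursday's
- how much target is there at the end, in percent of the substrate charged: Friday's
- how much target is there at the end, in percent of the substrate charged: Wednesday's

I build the flask up, and I work with the fraction left, taking a mean rate so that each loss is a plain exponential.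

1. Take the main chain by itself. Target then has room for 70.0% of the substrate charged.

2. Add the side reaction of substrate with second reagent. It competes with the partner for substrate, and the two stand in the selectivity factor s = k·c(partner)/k·c(second reagent), each k being that step's own constant, which is 1.33 at 40 °C with the starting amounts and 1.2 at the start on Friday's. Second reagent falls as it is used, so I take it midway, which gives a reckoned side product of 27.2% and cuts the room to 42.8%.

3. Add the rest. The protic impurity and the first step draw partner down, so its mean is nearer 0.100 M. My reckoned side product rises to 32.7%, and the room for target, the share of the substrate charge that second reagent can still reach once side product has had its part, is 37.3%. I carry this room, reckoned at 40 °C, to Thursday's, Wednesday's and Friday's. Held at its full charge, the third reagent decays by 2.02% of that charge over the run on Thursday's, less than the excess of its charge over what the room needs, so I leave the room as it stands.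

4. Add time. As a clock I take substrate's time constant at the starting amounts, 1/(k·c(partner) + k·c(second reagent)), which is 0.585 h on Thursday's, 2.48 h on Wednesday's, 12.8 h on Friday's. In my reckoning the room starts to fill only after that clock, as a pseudo-first-order decay of the unfilled fraction at k·c(intermediate A), with the constant of the step from intermediate A to intermediate B and with intermediate A taken at a mean of 0.0350 M. On Wednesday's, intermediate B passes on at k·c(third reagent), faster than that decay, so I count the step that makes intermediate B as the rate-limiting step there.

5. Read the fraction left unfilled. It is 0.0634% on Thursday's and 37.8% on Wednesday's, so I reckon target at 37.3% and 23.2%. On Friday's, 8.0 h ends before the clock, so I reckon nothing there, and in this reckoning Thursday's leads.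

The forecast names Thursday's with 39%, 1.4% on Friday's and 21% on Wednesday's, holding that at 20 °C “the three-step sequence has a long lag”, and it parts from my reckoning on Friday's, where it expects some target and I reckon none.

The simulation gives Thursday's in the lead, with 38.3% there, 19.8% on Wednesday's and 1.24% on Friday's.

Now leave Friday's flask until 20 h, amounts and temperature held. The clock of 12.8 h has been passed by 7.20 h, so I reckon the fraction unfilled at 83.8%, and the room of 37.3% then holds a reckoned 6.04% of target. That flask reads 6.86% of target, with 31.0% of substrate still there.

Its constants are made up.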